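**Plan**

1. Numbering (labdane type): ring A = C1–C5 and C10, ring B = C5–C10, C17 = methylidene on C8, side chain C11–C15 on C9, C18 = CH2OAc and C19 = CH3 on C4, C20 = CH3 on C10. The SMILES is read as the cis-fused (4R,5S,9S,10R) isomer: H-5, C19, C20 and C11 on one face, C18 on the other.
2. Cuts: C12–C13 (alkylzinc plus (Z)-alkenyl iodide), C8–C9 (ring B), C4–C19 (enolate methylation), C9=C11 (olefination of a C9 aldehyde), then C1–C2 and C5–C10 (Diels–Alder). The diene goes back to a Baylis–Hillman adduct.
3. Forward, ring A comes first by a catalytic asymmetric endo Diels–Alder of methacrolein with a 2-silyloxy diene. The catalyst fixes C10, the endo rule puts the formyl carbon C9 cis to the C6–C8 arm (sets C5), and the adduct is a silyl enol ether regiodefined at C3=C4.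
4. C4 is quaternised by methylation anti to the C5 arm (substrate control). C3 is then masked as a dioxolane, a temporary ring that also fixes the ring A chair.
5. Ring B closes last. C8, as a vinyl radical from the 2-bromoallyl terminus, lies 1,6 to the enoate β-carbon C9 held on quaternary C10, so one 6-exo closure gives the cis-decalin, the C9 centre and the C8=C17 methylidene, with C12 left as an ester.
6. The C12 ester becomes the iodide and is coupled with ethyl (Z)-3-iodobut-2-enoate with retention (13Z). Unmasking and acetylation finish the route.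

Key step: step 10

Remark: in step 6 the facial sense is assigned from the accepted binding model of protonated oxazaborolidines (formyl C–H···O contact, s-trans enal); if the opposite sense were found, the equally available (R)-catalyst would be used with nothing else changed.
Abbreviation: TBS = tert-butyldimethylsilyl.

**Route**

Step 1
Reactants: 1 tert-butyl acetate; 2 2,3-dibromopropene
Product: 4 tert-butyl 4-bromopent-4-enoate, via lithium enolate 3 (not isolated)
Conditions: LiN(i-Pr)2 (1.1 equiv), THF, −78 °C; then 2 (0.9 equiv), −78 → −20 °C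
Reagents that add atoms: none
Why: Ester enolate alkylation: the lithium enolate displaces the allylic bromide (direct and allylic displacement give the same 2-bromoallyl product), the vinylic C–Br bond is inert, and the tert-butyl ester suppresses Claisen self-condensation.

Step 2
Reactants: 4 tert-butyl 4-bromopent-4-enoate
Product: 5 4-bromopent-4-enal
Conditions: i-Bu2AlH (1.1 equiv), CH2Cl2, −78 °C; aqueous potassium sodium tartrate
Reagents that add atoms: none
Why: Partial reduction of an ester by i-Bu2AlH: the tetrahedral aluminium hemiacetal is stable at −78 °C and should release the aldehyde only on hydrolytic work-up.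

Step 3
Reactants: 5 4-bromopent-4-enal; 6 methyl vinyl ketone
Product: 7 7-bromo-4-hydroxy-3-methylideneoct-7-en-2-one (racemic)
Conditions: 1,4-diazabicyclo[2.2.2]octane (0.5 equiv), 6 (3 equiv), neat, rt, 3–4 d
Reagents that add atoms: none
Why: Morita–Baylis–Hillman reaction: the amine adds to the enone, the resulting enolate adds to the aldehyde and the amine is expelled; the carbinol centre is racemic and is erased in step 4.

Step 4
Reactants: 7 7-bromo-4-hydroxy-3-methylideneoct-7-en-2-one
Product: 10 (3E)-7-bromo-3-(hydroxymethyl)octa-3,7-dien-2-one, via secondary acetate 8 (not isolated), via rearranged primary acetate 9 (not isolated)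
Conditions: Ac2O (1.5 equiv), Me3SiOTf (10 mol %), CH2Cl2, 0 °C → rt; then MeOH, HCl (0.3 equiv, from AcCl), rt
Reagents that add atoms: none
Why: O-Acetylation, then Lewis-acid-catalysed 1,3-acyloxy transposition of the Baylis–Hillman acetate to the thermodynamically preferred trisubstituted (E)-allylic acetate (chain trans to the acetyl group), then acid-catalysed transesterification, chosen over base so that no SN2′ displacement of the allylic acetate can occur.

Step 5
Reactants: 10 (3E)-7-bromo-3-(hydroxymethyl)octa-3,7-dien-2-one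
Product: 11 (3E)-7-bromo-2-(TBSO)-3-(TBSO-methyl)octa-1,3,7-triene
Conditions: t-BuMe2SiOTf (2.3 equiv), Et3N (3.5 equiv), CH2Cl2, −78 → 0 °C
Reagents that add atoms: tert-butyldimethylsilyl trifluoromethanesulfonate CC(C)(C)[Si](C)(C)OS(=O)(=O)C(F)(F)F
Why: Silylation with a silyl triflate and amine base: the primary alcohol is silylated and the methyl ketone is enolised kinetically on the methyl side to the cross-conjugated 2-silyloxy diene, which leaves the (E) C4=C5 geometry untouched.

Step 6
Reactants: 11 (3E)-7-bromo-2-(TBSO)-3-(TBSO-methyl)octa-1,3,7-triene; 12 methacrolein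
Product: 13 (1S,2R)-2-(3-bromobut-3-en-1-yl)-4-(TBSO)-3-(TBSO-methyl)-1-methylcyclohex-3-ene-1-carbaldehyde (formyl cis to the bromobutenyl arm)
Conditions: (S)-tetrahydro-1-(2-methylphenyl)-3,3-diphenyl-1H,3H-pyrrolo[1,2-c][1,3,2]oxazaborole (20 mol %) activated with HN(SO2CF3)2 (20 mol %), 12 (2 equiv), CH2Cl2, −78 → −40 °C; Et3N quench
Reagents that add atoms: none
Why: Catalytic enantioselective Diels–Alder reaction of an α-substituted acrolein activated by a chiral cationic oxazaborolidine: the 2-silyloxy group (para) and the terminal alkyl group (ortho) direct the same regiochemistry, the endo (formyl) transition state of the (E)-diene should place the formyl group cis to the bromobutenyl arm (relative configuration C5/C10), and the catalyst blocks one face of the s-trans enal, which sets the quaternary centre C10 absolutely.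

Step 7
Reactants: 13 Diels–Alder aldehyde; 14 trimethyl phosphonoacetate
Product: 15 methyl (2E)-3-[(1R,2S)-2-(3-bromobut-3-en-1-yl)-4-(TBSO)-3-(TBSO-methyl)-1-methylcyclohex-3-en-1-yl]prop-2-enoate
Conditions: NaH (1.3 equiv), 14 (1.4 equiv), THF, 0 °C → rt
Reagents that add atoms: none
Why: Horner–Wadsworth–Emmons olefination of a non-enolisable α-quaternary aldehyde with a stabilised phosphonate anion should give the (E)-enoate, the silyl enol ether and vinyl bromide being inert to the reagent.

Step 8
Reactants: 15 silyl enol ether enoate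
Product: 17 methyl (2E)-3-[(1R,2S,3R)-2-(3-bromobut-3-en-1-yl)-3-(TBSO-methyl)-1,3-dimethyl-4-oxocyclohexyl]prop-2-enoate, via sulfonium enolate 16 (not isolated)
Conditions: MeI (5 equiv), (Me2N)3S+ Me3SiF2− (1.1 equiv), THF, −78 → −20 °C
Reagents that add atoms: iodomethane CI
Why: Regiospecific alkylation of a silyl enol ether through its fluoride-generated enolate: the enol silyl ether is cleaved much faster than the primary silyl ether, only C4 can be alkylated, and methyl iodide should enter anti to the adjacent C5 arm and to the axial C10 alkenyl arm (substrate control), i.e. on the face of H-5 and C20, which sets the C4 quaternary centre.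

Step 9
Reactants: 17 methylated ketone
Product: 18 methyl (2E)-3-[(6R,7S,8R)-7-(3-bromobut-3-en-1-yl)-6-(TBSO-methyl)-6,8-dimethyl-1,4-dioxaspiro[4.5]decan-8-yl]prop-2-enoate
Conditions: (Me3SiOCH2)2 (3 equiv), Me3SiOTf (15 mol %), CH2Cl2, −78 → −20 °C; pyridine quench
Reagents that add atoms: 1,2-bis(trimethylsilyloxy)ethane C[Si](C)(C)OCCO[Si](C)(C)C
Why: Acetalisation under aprotic conditions with the bis(trimethylsilyl) ether of ethylene glycol and catalytic Me3SiOTf, a method suited to hindered α-quaternary ketones that leaves the silyl ether, the enoate and the vinyl bromide untouched.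

Step 10
Reactants: 18 dioxolane vinyl bromide
Product: 19 methyl 2-[(1S,4aS,5R,8aR)-5-(TBSO-methyl)-6,6-(ethane-1,2-diyldioxy)-5,8a-dimethyl-2-methylidenedecahydronaphthalen-1-yl]acetate
Conditions: Bu3SnH (1.3 equiv) and 2,2′-azobis(2-methylpropionitrile) (0.2 equiv) added by syringe pump over 6 h to 18 (0.01 M) in benzene, 80 °C; aqueous KF work-up
Reagents that add atoms: none
Why: Bu3Sn• abstracts bromine from C8 to give a σ-vinyl radical, which adds 6-exo-trig to the β-carbon C9 of the enoate (polarity-matched; the α-ester radical at C11 then takes H from Bu3SnH and the chain is carried on), so that ring B, the C8–C9 bond and the C8=C17 methylidene arise together. The closest known reaction type is the tin-hydride vinyl radical cyclization of 2-bromo-1-alkenes onto acrylate acceptors. Ring B closes in the 6-exo-trig mode through a chair-like transition state; 7-endo attack at C11 is disfavoured by the enoate polarisation and would give an unstabilised secondary radical. C9 is the only new stereocentre and is set by substrate control: with the dioxolane in place, the ring A chair carrying the C5 arm equatorial and the C10 alkenyl arm axial is the only one free of both an O/C6 and a CH3/CH3 syn-diaxial pair, and in that chair C11 must sit pseudo-equatorial on the forming ring because a pseudo-axial C11 would be syn-diaxial to C4, which should place C11 cis to C20 and give the cis-fused decalin. The step needs ring closure to outrun hydrogen capture by the vinyl radical, which slow addition of the stannane at high dilution secures, and it needs the absence of a competing 5-exo acceptor, which is why C4 is quaternised before this step.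

Step 11
Reactants: 19 decalin methyl ester
Product: 20 2-[(1S,4aS,5R,8aR)-5-(TBSO-methyl)-6,6-(ethane-1,2-diyldioxy)-5,8a-dimethyl-2-methylidenedecahydronaphthalen-1-yl]ethan-1-ol
Conditions: LiAlH4 (1.0 equiv), THF, 0 °C
Reagents that add atoms: none
Why: Hydride reduction of the ester to the primary alcohol; the ketal, the silyl ether and the isolated 1,1-disubstituted alkene are inert to LiAlH4.

Step 12
Reactants: 20 primary alcohol
Product: 21 the corresponding 1-(2-iodoethyl)decalin (C12 iodide)
Conditions: PPh3 (1.3 equiv), imidazole (2 equiv), I2 (1.3 equiv), CH2Cl2, 0 °C → rt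
Reagents that add atoms: iodine II
Why: Appel-type iodination: the unhindered primary alcohol is activated as its oxyphosphonium salt and displaced by iodide (SN2), the buffered medium sparing ketal and silyl ether.

Step 13
Reactants: 22 ethyl but-2-ynoate
Product: 23 ethyl (2Z)-3-iodobut-2-enoate
Conditions: NaI (1.6 equiv), AcOH, 115 °C
Reagents that add atoms: sodium iodide [Na+].[I-]
Why: Hydroiodination of an ynoate: conjugate addition of iodide and protonation of the allenolate give the anti adduct, i.e. the (Z)-β-iodo enoate, as the kinetic product.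

Step 14
Reactants: 21 C12 iodide; 23 ethyl (2Z)-3-iodobut-2-enoate
Product: 25 ethyl (2Z)-5-[(1S,4aS,5R,8aR)-5-(TBSO-methyl)-6,6-(ethane-1,2-diyldioxy)-5,8a-dimethyl-2-methylidenedecahydronaphthalen-1-yl]-3-methylpent-2-enoate, via alkylzinc iodide 24 (not isolated)
Conditions: activated Zn dust (3 equiv), LiCl, THF, 40 °C; then Pd(PPh3)4 (5 mol %), 23 (1.2 equiv), THF/DMF, rt
Reagents that add atoms: none
Why: Negishi coupling: zinc inserts into the primary C–I bond and the alkylzinc iodide is coupled under Pd catalysis with the alkenyl iodide with retention of its geometry, which fixes the (Z)-trisubstituted alkene; ketal, silyl ether and ester are compatible with the organozinc.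

Step 15
Reactants: 25 protected ethyl ester
Product: 27 (2Z)-5-[(1S,4aS,5R,8aR)-5-(hydroxymethyl)-5,8a-dimethyl-2-methylidene-6-oxodecahydronaphthalen-1-yl]-3-methylpent-2-enoic acid, via lithium carboxylate 26 (not isolated)
Conditions: LiOH (5 equiv), THF/MeOH/H2O, 50 °C; then 2 M HCl to pH 1, rt
Reagents that add atoms: lithium hydroxide [Li+].[OH-]; water O
Why: Saponification while ketone and alcohol are still masked (so that no β-hydroxy ketone meets base), followed by acidification, at which the dioxolane of the hindered ketone and the primary silyl ether are hydrolysed; dilute acid at room temperature should leave the 1,1-disubstituted alkene and the (Z)-enoic acid unchanged.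

Step 16
Reactants: 27 hydroxy keto acid
Product: 29 (2Z)-5-[(1S,4aS,5R,8aR)-5-(acetyloxymethyl)-5,8a-dimethyl-2-methylidene-6-oxodecahydronaphthalen-1-yl]-3-methylpent-2-enoic acid (target), via mixed anhydride 28 (not isolated)
Conditions: Ac2O (3 equiv), pyridine, 4-(dimethylamino)pyridine (10 mol %), CH2Cl2, rt; then THF/aqueous NaHCO3, rt; acidify to pH 3
Reagents that add atoms: acetic anhydride CC(=O)OC(C)=O
Why: Nucleophile-catalysed acylation of the neopentyl primary alcohol with Ac2O; the carboxylic acid is converted transiently into the mixed anhydride, which the aqueous bicarbonate work-up hydrolyses back to the acid, and the β-acetoxy ketone cannot eliminate because C4 carries no hydrogen.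

**Compound list**

1 | tert-butyl acetate | CC(=O)OC(C)(C)C | starting material
2 | 2,3-dibromopropene | C=C(Br)CBr | starting material
3 | lithium enolate of tert-butyl acetate | C=C([O-])OC(C)(C)C.[Li+] | intermediate (not isolated)
4 | tert-butyl 4-bromopent-4-enoate | C=C(Br)CCC(=O)OC(C)(C)C | intermediate
5 | 4-bromopent-4-enal | C=C(Br)CCC=O | intermediate
6 | methyl vinyl ketone (but-3-en-2-one) | CC(=O)C=C | starting material
7 | 7-bromo-4-hydroxy-3-methylideneoct-7-en-2-one (racemic) | CC(=O)C(=C)C(O)CCC(Br)=C | intermediate
8 | 7-bromo-3-methylidene-2-oxooct-7-en-4-yl acetate (racemic) | CC(=O)C(=C)C(OC(C)=O)CCC(Br)=C | intermediate (not isolated)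
9 | (2E)-2-acetyl-6-bromohepta-2,6-dien-1-yl acetate | CC(=O)/C(COC(C)=O)=C/CCC(Br)=C | intermediate (not isolated)
10 | (3E)-7-bromo-3-(hydroxymethyl)octa-3,7-dien-2-one | CC(=O)/C(CO)=C/CCC(Br)=C | intermediate
11 | (3E)-7-bromo-2-[(tert-butyldimethylsilyl)oxy]-3-{[(tert-butyldimethylsilyl)oxy]methyl}octa-1,3,7-triene | C=C(O[Si](C)(C)C(C)(C)C)/C(CO[Si](C)(C)C(C)(C)C)=C/CCC(Br)=C | intermediate
12 | methacrolein (2-methylprop-2-enal) | CC(=C)C=O | starting material
13 | (1S,2R)-2-(3-bromobut-3-en-1-yl)-4-[(tert-butyldimethylsilyl)oxy]-3-{[(tert-butyldimethylsilyl)oxy]methyl}-1-methylcyclohex-3-ene-1-carbaldehyde | C=C(Br)CC[C@H]1[C@@](C)(C=O)CCC(O[Si](C)(C)C(C)(C)C)=C1CO[Si](C)(C)C(C)(C)C | intermediate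
14 | trimethyl phosphonoacetate | COC(=O)CP(=O)(OC)OC | starting material
15 | methyl (2E)-3-[(1R,2S)-2-(3-bromobut-3-en-1-yl)-4-[(tert-butyldimethylsilyl)oxy]-3-{[(tert-butyldimethylsilyl)oxy]methyl}-1-methylcyclohex-3-en-1-yl]prop-2-enoate | C=C(Br)CC[C@H]1[C@@](C)(/C=C/C(=O)OC)CCC(O[Si](C)(C)C(C)(C)C)=C1CO[Si](C)(C)C(C)(C)C | intermediate
16 | tris(dimethylamino)sulfonium enolate formed from 15 by loss of the enol silyl group | C=C(Br)CC[C@H]1[C@@](C)(/C=C/C(=O)OC)CCC([O-])=C1CO[Si](C)(C)C(C)(C)C.CN(C)[S+](N(C)C)N(C)C | intermediate (not isolated)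
17 | methyl (2E)-3-[(1R,2S,3R)-2-(3-bromobut-3-en-1-yl)-3-{[(tert-butyldimethylsilyl)oxy]methyl}-1,3-dimethyl-4-oxocyclohexyl]prop-2-enoate | C=C(Br)CC[C@H]1[C@@](C)(/C=C/C(=O)OC)CCC(=O)[C@@]1(C)CO[Si](C)(C)C(C)(C)C | intermediate
18 | methyl (2E)-3-[(6R,7S,8R)-7-(3-bromobut-3-en-1-yl)-6-{[(tert-butyldimethylsilyl)oxy]methyl}-6,8-dimethyl-1,4-dioxaspiro[4.5]decan-8-yl]prop-2-enoate | C=C(Br)CC[C@H]1[C@@](C)(/C=C/C(=O)OC)CCC2(OCCO2)[C@@]1(C)CO[Si](C)(C)C(C)(C)C | intermediate
19 | methyl 2-[(1S,4aS,5R,8aR)-5-{[(tert-butyldimethylsilyl)oxy]methyl}-6,6-(ethane-1,2-diyldioxy)-5,8a-dimethyl-2-methylidenedecahydronaphthalen-1-yl]acetate | C=C1CC[C@H]2[C@](C)(CCC3(OCCO3)[C@@]2(C)CO[Si](C)(C)C(C)(C)C)[C@H]1CC(=O)OC | intermediate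
20 | 2-[(1S,4aS,5R,8aR)-5-{[(tert-butyldimethylsilyl)oxy]methyl}-6,6-(ethane-1,2-diyldioxy)-5,8a-dimethyl-2-methylidenedecahydronaphthalen-1-yl]ethan-1-ol | C=C1CC[C@H]2[C@](C)(CCC3(OCCO3)[C@@]2(C)CO[Si](C)(C)C(C)(C)C)[C@H]1CCO | intermediate
21 | the 1-(2-iodoethyl) analogue of 20 (C12 iodide), same (1S,4aS,5R,8aR) configuration | C=C1CC[C@H]2[C@](C)(CCC3(OCCO3)[C@@]2(C)CO[Si](C)(C)C(C)(C)C)[C@H]1CCI | intermediate
22 | ethyl but-2-ynoate | CC#CC(=O)OCC | starting material
23 | ethyl (2Z)-3-iodobut-2-enoate | C/C(I)=C/C(=O)OCC | intermediate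
24 | alkylzinc iodide from 21 | C=C1CC[C@H]2[C@](C)(CCC3(OCCO3)[C@@]2(C)CO[Si](C)(C)C(C)(C)C)[C@H]1CC[Zn]I | intermediate (not isolated)
25 | ethyl (2Z)-5-[(1S,4aS,5R,8aR)-5-{[(tert-butyldimethylsilyl)oxy]methyl}-6,6-(ethane-1,2-diyldioxy)-5,8a-dimethyl-2-methylidenedecahydronaphthalen-1-yl]-3-methylpent-2-enoate | C=C1CC[C@H]2[C@](C)(CCC3(OCCO3)[C@@]2(C)CO[Si](C)(C)C(C)(C)C)[C@H]1CC/C(C)=C\C(=O)OCC | intermediate
26 | lithium carboxylate of 25 (ketal and silyl ether intact) | C=C1CC[C@H]2[C@](C)(CCC3(OCCO3)[C@@]2(C)CO[Si](C)(C)C(C)(C)C)[C@H]1CC/C(C)=C\C(=O)[O-].[Li+] | intermediate (not isolated)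
27 | (2Z)-5-[(1S,4aS,5R,8aR)-5-(hydroxymethyl)-5,8a-dimethyl-2-methylidene-6-oxodecahydronaphthalen-1-yl]-3-methylpent-2-enoic acid | C=C1CC[C@H]2[C@](C)(CCC(=O)[C@@]2(C)CO)[C@H]1CC/C(C)=C\C(=O)O | intermediate
28 | mixed acetic anhydride of the target acid | C=C1CC[C@H]2[C@](C)(CCC(=O)[C@@]2(C)COC(C)=O)[C@H]1CC/C(C)=C\C(=O)OC(C)=O | intermediate (not isolated)
29 | (2Z)-5-[(1S,4aS,5R,8aR)-5-(acetyloxymethyl)-5,8a-dimethyl-2-methylidene-6-oxodecahydronaphthalen-1-yl]-3-methylpent-2-enoic acid | C=C1CC[C@H]2[C@](C)(CCC(=O)[C@@]2(C)COC(C)=O)[C@H]1CC/C(C)=C\C(=O)O | target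

**Count**

Total steps: 16. Longest linear sequence: 15 (steps 1–12 and 14–16; step 13 is a one-step side branch).

**Steps most likely to fail, with fallbacks**

Step 6. The fully substituted diene may turn over slowly on the chiral catalyst, so that facial discrimination and endo preference erode, while acid-promoted loss of silanol from the allylic silyl ether competes. The fallback gives up catalyst control and resolves instead. It sets out from 11 and 12 with an achiral promoter (Me2AlCl, CH2Cl2, −78 °C), which should still give the endo adduct, now as 13 together with its mirror image ent-13 F1. The mixture is condensed with (1S,2S)-N,N′-dimethyl-1,2-diphenylethane-1,2-diamine (molecular sieves, Et2O, rt) to two diastereomeric aminals, the imidazolidine of 13 F2 and the imidazolidine of ent-13 F3, which are separated by chromatography. Brief treatment of F2 with wet silica gel or dilute aqueous acetic acid releases the aldehyde, and the route is rejoined at 13.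

Step 10. The vinyl radical may capture hydrogen from the stannane before ring closure, and at 80 °C the chair preference that controls the C9 face may leak. The fallback replaces the radical chain by a closed-shell carbopalladation. From 18, a reductive Heck cyclization (Pd(OAc)2 10 mol %, PPh3, HCO2Na, Bu4NCl, DMF, 80 °C) should insert the enoate 6-exo into the alkenyl–palladium bond and reduce the resulting palladium enolate with formate. This gives 19 directly, with no new isolated compound. Because the insertion takes place on the metal, PPh3 can be exchanged for a chiral bisphosphine such as 2,2′-bis(diphenylphosphino)-1,1′-binaphthyl, using the enantiomer that gives 19, to put the C9 face under ligand control if substrate control proves insufficient.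

Step 8. The fluoride-generated enolate may lose silanolate from C18 (β-elimination to an α-methylidene ketone), and O-methylation may compete with C-methylation. The fallback introduces the methyl carbon without an enolate. From 15, Simmons–Smith cyclopropanation of the electron-rich enol ether (Et2Zn, CH2I2, CH2Cl2, 0 °C), expected on the face away from the C5 arm, gives the siloxycyclopropane F4. HCl in MeOH then opens the cyclopropane at the CH2–C(OSi) bond and removes both silyl groups to give the hydroxy ketone F5, which already carries the C4 methyl on the face of H-5. Resilylation of the primary alcohol (t-BuMe2SiCl, imidazole, DMF) rejoins the route at 17.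

**Further compounds**

F1 | step 6 | ent-13, (1R,2S)-enantiomer of the Diels–Alder aldehyde | C=C(Br)CC[C@@H]1[C@](C)(C=O)CCC(O[Si](C)(C)C(C)(C)C)=C1CO[Si](C)(C)C(C)(C)C
F2 | step 6 | imidazolidine of 13 with the (4S,5S)-1,3-dimethyl-4,5-diphenyl ring | C=C(Br)CC[C@H]1[C@@](C)(C2N(C)[C@@H](c3ccccc3)[C@H](c3ccccc3)N2C)CCC(O[Si](C)(C)C(C)(C)C)=C1CO[Si](C)(C)C(C)(C)C
F3 | step 6 | imidazolidine of ent-13 with the (4S,5S)-1,3-dimethyl-4,5-diphenyl ring | C=C(Br)CC[C@@H]1[C@](C)(C2N(C)[C@@H](c3ccccc3)[C@H](c3ccccc3)N2C)CCC(O[Si](C)(C)C(C)(C)C)=C1CO[Si](C)(C)C(C)(C)C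
F0 | step 10 | none | none
F4 | step 8 | siloxycyclopropane from 15 (CH2 bridge across C3–C4 on the face of H-5 and C20) | C=C(Br)CC[C@H]1[C@@](C)(/C=C/C(=O)OC)CC[C@]2(O[Si](C)(C)C(C)(C)C)C[C@]12CO[Si](C)(C)C(C)(C)C
F5 | step 8 | methyl (2E)-3-[(1R,2S,3R)-2-(3-bromobut-3-en-1-yl)-3-(hydroxymethyl)-1,3-dimethyl-4-oxocyclohexyl]prop-2-enoate | C=C(Br)CC[C@H]1[C@@](C)(/C=C/C(=O)OC)CCC(=O)[C@@]1(C)CO
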